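**Retrosynthetic overview**
1. Target 15 ← hydrogenolysis of the two benzyl ethers of 14 ← ionic hydrogenation of the C7=C8 alkene of dihydronaphthalene 13; C8 is held one oxidation level up so that it can be set last.
2. 13 ← acyclic ketone 6 + benzylic chloride 9: benzylmagnesium addition makes C7–C8, acid then closes ring B by Friedel–Crafts bonding of C2 to C7' and dehydrates. Ring B is the only ring made; rings A and C are bought.
3. Enabling feature: C7' is benzylic to ring C, whose C4' oxygen is para to it, so it ionises easily. C2 of ring A is ortho to the C3 methoxy, para to the C5 methoxy and equivalent to C6, so ring closure has no regiochemical choice. The C4 oxygen para to C7 later makes protonation at C8 reversible.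
4. 6 ← Evans syn aldol of 1 with 2, then Weinreb amide, silyl ether, MeMgBr; 9 ← aldehyde 7 by reduction and chlorination.
5. Stereocontrol: C8' comes from the aldol; C7' is erased and reset trans to C8' during ring closure; C8 is set cis to C8' by substrate-controlled protonation.

Key step: step 7

Remark: lignan numbering is used (ring A = fused trioxygenated ring C1–C6; ring B = C7, C8, C8', C7', C2, C1; ring C = pendant guaiacyl ring C1'–C6'), and compounds 1, 2 and 7 are taken as commercial.

**Step 1**
Reactants: 1 (S)-4-benzyl-3-propionyloxazolidin-2-one; 2 4-(benzyloxy)-3-methoxybenzaldehyde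
Product: 3 (S)-4-benzyl-3-[(2S,3S)-3-[4-(benzyloxy)-3-methoxyphenyl]-3-hydroxy-2-methylpropanoyl]oxazolidin-2-one
Conditions: Bu2BOTf, i-Pr2NEt, CH2Cl2, 0 °C; add 2, −78 to 0 °C; pH 7 buffer, MeOH, H2O2 work-up
Reagents that add atoms: none
Why: Evans syn aldol reaction: the dibutylboron-mediated addition runs through a closed Zimmerman–Traxler chair in which the benzyl group of the auxiliary shields one face, which should set the two new stereocenters as (2S,3S); only the methyl-bearing one (the future C8') has to reach the target.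

**Step 2**
Reactants: 3 (S)-4-benzyl-3-[(2S,3S)-3-[4-(benzyloxy)-3-methoxyphenyl]-3-hydroxy-2-methylpropanoyl]oxazolidin-2-one
Product: 4 (2S,3S)-3-[4-(benzyloxy)-3-methoxyphenyl]-3-hydroxy-N-methoxy-N,2-dimethylpropanamide
Conditions: MeNHOMe·HCl, AlMe3, CH2Cl2, −20 to 0 °C
Reagents that add atoms: N,O-dimethylhydroxylamine hydrochloride, CNOC.Cl
Why: Weinreb amide formation by AlMe3-mediated aminolysis: the exocyclic imide carbonyl, activated by the neighbouring free hydroxyl, should be attacked selectively, releasing the auxiliary without touching either stereocenter.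

**Step 3**
Reactants: 4 (2S,3S)-3-[4-(benzyloxy)-3-methoxyphenyl]-3-hydroxy-N-methoxy-N,2-dimethylpropanamide
Product: 5 (2S,3S)-3-[4-(benzyloxy)-3-methoxyphenyl]-3-[(tert-butyldimethylsilyl)oxy]-N-methoxy-N,2-dimethylpropanamide
Conditions: TBSOTf, 2,6-lutidine, CH2Cl2, −78 to 0 °C
Reagents that add atoms: tert-butyldimethylsilyl trifluoromethanesulfonate, CC(C)(C)[Si](C)(C)OS(=O)(=O)C(F)(F)F
Why: Silylation of the secondary benzylic alcohol with a silyl triflate and a hindered base; the ether blocks retro-aldol cleavage in the two organometallic steps that follow and later serves as the leaving group at C7'.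

**Step 4**
Reactants: 5 (2S,3S)-3-[4-(benzyloxy)-3-methoxyphenyl]-3-[(tert-butyldimethylsilyl)oxy]-N-methoxy-N,2-dimethylpropanamide
Product: 6 (3S,4S)-4-[4-(benzyloxy)-3-methoxyphenyl]-4-[(tert-butyldimethylsilyl)oxy]-3-methylbutan-2-one
Conditions: MeMgBr, THF, 0 °C; H2O work-up
Reagents that add atoms: methylmagnesium bromide, C[Mg]Br
Why: Weinreb ketone synthesis: N-methoxy-N-methyl amides take up only one equivalent of Grignard reagent, so the methyl ketone (the future C8 with its methyl) is released on work-up and is never exposed to the basic reagent.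

**Step 5**
Reactants: 7 4-(benzyloxy)-3,5-dimethoxybenzaldehyde
Product: 8 [4-(benzyloxy)-3,5-dimethoxyphenyl]methanol
Conditions: NaBH4, MeOH, 0 °C
Reagents that add atoms: none
Why: Borohydride reduction of the aromatic aldehyde to the benzylic alcohol; no stereocenter is involved.

**Step 6**
Reactants: 8 [4-(benzyloxy)-3,5-dimethoxyphenyl]methanol
Product: 9 2-(benzyloxy)-5-(chloromethyl)-1,3-dimethoxybenzene
Conditions: SOCl2, CH2Cl2, 0 °C to rt
Reagents that add atoms: thionyl chloride, O=S(Cl)Cl
Why: Deoxychlorination of the electron-rich benzylic alcohol with thionyl chloride gives the benzylic chloride needed for magnesium insertion.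

**Step 7**
Reactants: 6 (3S,4S)-4-[4-(benzyloxy)-3-methoxyphenyl]-4-[(tert-butyldimethylsilyl)oxy]-3-methylbutan-2-one; 9 2-(benzyloxy)-5-(chloromethyl)-1,3-dimethoxybenzene
Product: 13 (1R,2S)-7-(benzyloxy)-1-[4-(benzyloxy)-3-methoxyphenyl]-6,8-dimethoxy-2,3-dimethyl-1,2-dihydronaphthalene, via benzylic Grignard reagent 10 (not isolated), via acyclic tertiary carbinol 11 (not isolated), via cyclised carbinol 12 (not isolated)
Conditions: Mg turnings, THF, 0 °C (9 to 10); add to 6, LaCl3·2LiCl (30 mol %), CH2Cl2–THF, −78 to −20 °C; then TFA (excess) in the same flask, −20 °C to rt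
Reagents that add atoms: none
Why: The benzylic Grignard reagent 10 adds 1,2 to the ketone of 6 and makes the C7–C8 bond as carbinol 11 (both C8 epimers, which is harmless because this centre is erased below). On acidification the C7' silyl ether, benzylic to ring C with its para oxygen, ionises long before the unactivated tertiary alcohol, and C2 of ring A (ortho to one methoxy, para to the other, equivalent to C6) captures the cation in an intramolecular Friedel–Crafts alkylation to give 12; the closest known reaction type is the acid-mediated cyclisation of 7'-oxygenated dibenzylbutane lignans to aryltetralins. Ring B closes as a six-membered ring, 6-endo with respect to the attacking arene bond, helped by the fully substituted C8. The new C7' stereocenter is controlled by the C8' methyl: the planar cation is captured so that ring C ends up trans to that methyl, so the configuration that C7' had in 6 is irrelevant and any epimer mixture converges. On warming, E1 loss of water from C8 takes a benzylic C7 proton and gives the conjugated styrene 13. The step needs ionisation at C7' before C8 (secured by the electron-rich ring C) and proton loss toward C7 rather than C8' (secured by conjugation with ring A, 13 being the most stable alkene isomer).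

**Step 8**
Reactants: 13 (1R,2S)-7-(benzyloxy)-1-[4-(benzyloxy)-3-methoxyphenyl]-6,8-dimethoxy-2,3-dimethyl-1,2-dihydronaphthalene
Product: 14 (1R,2R,3R)-7-(benzyloxy)-1-[4-(benzyloxy)-3-methoxyphenyl]-6,8-dimethoxy-2,3-dimethyl-1,2,3,4-tetrahydronaphthalene
Conditions: TFA, CH2Cl2, −20 °C; Et3SiH added slowly, −20 to 0 °C
Reagents that add atoms: none
Why: Ionic hydrogenation of a styrene: protonation at C8 gives the C7 benzylic cation stabilised by the para C4 oxygen and should be reversible; the favoured cation carries the C8 methyl pseudoequatorial and cis to the C8' methyl (ring C is held pseudoaxial by the peri C3 methoxy and the C8' methyl is trans to it, so the other C8 epimer would suffer a 1,3-diaxial clash with ring C), and Et3SiH then delivers hydride to C7, which should set C8 as R under substrate control.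

**Step 9**
Reactants: 14 (1R,2R,3R)-7-(benzyloxy)-1-[4-(benzyloxy)-3-methoxyphenyl]-6,8-dimethoxy-2,3-dimethyl-1,2,3,4-tetrahydronaphthalene
Product: 15 (−)-(7'R,8R,8'R)-4,4'-dihydroxy-3,3',5-trimethoxy-2,7'-cyclolignan
Conditions: H2 (1 atm), 10% Pd/C, EtOAc–MeOH, rt
Reagents that add atoms: none
Why: Hydrogenolysis of both benzyl aryl ethers over palladium on carbon; no stereocenter is touched and the saturated ring B is inert.

**Compound list**
1 | (S)-4-benzyl-3-propionyloxazolidin-2-one | CCC(=O)N1[C@@H](Cc2ccccc2)COC1=O | starting material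
2 | 4-(benzyloxy)-3-methoxybenzaldehyde | COc1cc(C=O)ccc1OCc1ccccc1 | starting material
3 | (S)-4-benzyl-3-[(2S,3S)-3-[4-(benzyloxy)-3-methoxyphenyl]-3-hydroxy-2-methylpropanoyl]oxazolidin-2-one | C[C@H](C(=O)N1[C@@H](Cc2ccccc2)COC1=O)[C@H](O)c1ccc(OCc2ccccc2)c(OC)c1 | intermediate
4 | (2S,3S)-3-[4-(benzyloxy)-3-methoxyphenyl]-3-hydroxy-N-methoxy-N,2-dimethylpropanamide | C[C@H](C(=O)N(C)OC)[C@H](O)c1ccc(OCc2ccccc2)c(OC)c1 | intermediate
5 | (2S,3S)-3-[4-(benzyloxy)-3-methoxyphenyl]-3-[(tert-butyldimethylsilyl)oxy]-N-methoxy-N,2-dimethylpropanamide | C[C@H](C(=O)N(C)OC)[C@H](O[Si](C)(C)C(C)(C)C)c1ccc(OCc2ccccc2)c(OC)c1 | intermediate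
6 | (3S,4S)-4-[4-(benzyloxy)-3-methoxyphenyl]-4-[(tert-butyldimethylsilyl)oxy]-3-methylbutan-2-one | C[C@H](C(C)=O)[C@H](O[Si](C)(C)C(C)(C)C)c1ccc(OCc2ccccc2)c(OC)c1 | intermediate
7 | 4-(benzyloxy)-3,5-dimethoxybenzaldehyde | COc1cc(C=O)cc(OC)c1OCc1ccccc1 | starting material
8 | [4-(benzyloxy)-3,5-dimethoxyphenyl]methanol | COc1cc(CO)cc(OC)c1OCc1ccccc1 | intermediate
9 | 2-(benzyloxy)-5-(chloromethyl)-1,3-dimethoxybenzene | COc1cc(CCl)cc(OC)c1OCc1ccccc1 | intermediate
10 | [4-(benzyloxy)-3,5-dimethoxybenzyl]magnesium chloride (formed in the flask) | COc1cc(C[Mg]Cl)cc(OC)c1OCc1ccccc1 | intermediate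
11 | (3S,4S)-1-[4-(benzyloxy)-3,5-dimethoxyphenyl]-4-[4-(benzyloxy)-3-methoxyphenyl]-4-[(tert-butyldimethylsilyl)oxy]-2,3-dimethylbutan-2-ol, both C2 epimers (formed in the flask) | C[C@H](C(C)(O)Cc1cc(OC)c(OCc2ccccc2)c(OC)c1)[C@H](O[Si](C)(C)C(C)(C)C)c1ccc(OCc2ccccc2)c(OC)c1 | intermediate
12 | (3S,4R)-6-(benzyloxy)-4-[4-(benzyloxy)-3-methoxyphenyl]-5,7-dimethoxy-2,3-dimethyl-1,2,3,4-tetrahydronaphthalen-2-ol, both C2 epimers (formed in the flask) | COc1cc([C@@H]2c3c(cc(OC)c(OCc4ccccc4)c3OC)CC(C)(O)[C@H]2C)ccc1OCc1ccccc1 | intermediate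
13 | (1R,2S)-7-(benzyloxy)-1-[4-(benzyloxy)-3-methoxyphenyl]-6,8-dimethoxy-2,3-dimethyl-1,2-dihydronaphthalene | COc1cc([C@@H]2c3c(cc(OC)c(OCc4ccccc4)c3OC)C=C(C)[C@H]2C)ccc1OCc1ccccc1 | intermediate
14 | (1R,2R,3R)-7-(benzyloxy)-1-[4-(benzyloxy)-3-methoxyphenyl]-6,8-dimethoxy-2,3-dimethyl-1,2,3,4-tetrahydronaphthalene | COc1cc([C@@H]2c3c(cc(OC)c(OCc4ccccc4)c3OC)C[C@@H](C)[C@H]2C)ccc1OCc1ccccc1 | intermediate
15 | (−)-(7'R,8R,8'R)-4,4'-dihydroxy-3,3',5-trimethoxy-2,7'-cyclolignan | COc1cc([C@@H]2c3c(cc(OC)c(O)c3OC)C[C@@H](C)[C@H]2C)ccc1O | target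

**Step count**
Total step count: 9. Longest linear sequence: 7 steps (steps 1, 2, 3, 4, 7, 8, 9).

**Steps most likely to fail and fallbacks**

1. Step 7. What may go wrong: Wurtz-type homocoupling of the electron-rich benzylic chloride during magnesium insertion; enolisation of 6 instead of addition; or proton loss from the C8 cation toward C8', which would scramble the only preset stereocenter. The fallback makes the C7–C8 bond as an alkene from the start, so no cation is ever formed at C8. It sets out from chloride 9: PPh3 in toluene at reflux should give [4-(benzyloxy)-3,5-dimethoxybenzyl]triphenylphosphonium chloride F1. NaN(SiMe3)2 in THF should convert it into the ylide F2, and Wittig olefination of ketone 6 should give the acyclic trisubstituted styrene F3 as an E/Z mixture. TFA in CH2Cl2 should then ionise the C7' silyl ether; the styrene geometry can equilibrate by reversible protonation, and Friedel–Crafts closure of ring B should bring the route back at 13.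

2. Step 8. What may go wrong: hydride capture outrunning the protonation equilibrium, giving poor facial selectivity at C8, or cationic dimerisation of the styrene. The fallback sets C8 under plain thermodynamic control next to a carbonyl. It sets out from 13: hydroboration–oxidation (BH3·THF; then NaOH, H2O2) should place oxygen on C7 and give the 7-hydroxy derivative of 14, F4, with C7 and C8 uncontrolled. Dess–Martin oxidation followed by DBU equilibration should give the 7-oxo derivative of 14, tetralone F5, with the C8 methyl pseudoequatorial and cis to the C8' methyl. Et3SiH in TFA should then reduce the electron-rich aryl ketone to the methylene and come back to the route at 14.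

3. Step 2. What may go wrong: retro-aldol fragmentation of the electron-rich benzylic aldolate under the aluminium amide conditions, or opening of the oxazolidinone ring instead of exocyclic cleavage. The fallback reaches ketone 6 without any acyl transfer. It sets out from aldehyde 2: (Z)-crotylboration with the (Z)-crotyldiisopinocampheylborane antipode that delivers the syn (1S,2R) adduct should give (1S,2R)-1-[4-(benzyloxy)-3-methoxyphenyl]-2-methylbut-3-en-1-ol F6. Silylation (TBSCl, imidazole, DMF) should give its silyl ether F7, and Tsuji–Wacker oxidation of the terminal vinyl group (PdCl2, CuCl, O2, DMF–H2O) should come back to the route at 6.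

**Further compounds**
F1 | step 7 | [4-(benzyloxy)-3,5-dimethoxybenzyl]triphenylphosphonium chloride | COc1cc(C[P+](c2ccccc2)(c2ccccc2)c2ccccc2)cc(OC)c1OCc1ccccc1.[Cl-]
F2 | step 7 | [4-(benzyloxy)-3,5-dimethoxybenzylidene]triphenylphosphorane | COc1cc(C=P(c2ccccc2)(c2ccccc2)c2ccccc2)cc(OC)c1OCc1ccccc1
F3 | step 7 | tert-butyl{[(1S,2R)-4-[4-(benzyloxy)-3,5-dimethoxyphenyl]-1-[4-(benzyloxy)-3-methoxyphenyl]-2,3-dimethylbut-3-en-1-yl]oxy}dimethylsilane (E/Z mixture) | C[C@H](C(C)=Cc1cc(OC)c(OCc2ccccc2)c(OC)c1)[C@H](O[Si](C)(C)C(C)(C)C)c1ccc(OCc2ccccc2)c(OC)c1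
F4 | step 8 | 7-hydroxy derivative of 14 (C7 and C8 not controlled) | COc1cc([C@@H]2c3c(cc(OC)c(OCc4ccccc4)c3OC)C(O)C(C)[C@H]2C)ccc1OCc1ccccc1
F5 | step 8 | (2S,3S,4R)-6-(benzyloxy)-4-[4-(benzyloxy)-3-methoxyphenyl]-5,7-dimethoxy-2,3-dimethyl-3,4-dihydronaphthalen-1(2H)-one | COc1cc([C@@H]2c3c(cc(OC)c(OCc4ccccc4)c3OC)C(=O)[C@@H](C)[C@H]2C)ccc1OCc1ccccc1
F6 | step 2 | (1S,2R)-1-[4-(benzyloxy)-3-methoxyphenyl]-2-methylbut-3-en-1-ol | C=C[C@@H](C)[C@H](O)c1ccc(OCc2ccccc2)c(OC)c1
F7 | step 2 | {[(1S,2R)-1-[4-(benzyloxy)-3-methoxyphenyl]-2-methylbut-3-en-1-yl]oxy}(tert-butyl)dimethylsilane | C=C[C@@H](C)[C@H](O[Si](C)(C)C(C)(C)C)c1ccc(OCc2ccccc2)c(OC)c1
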